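Alder and ash hold the same c(free catalyst), 0.251 mM. Ash, with half the starting material, makes target at 0.0150 M d⁻¹ against alder's 0.0156 M d⁻¹, so between these two runs, at equal c(free catalyst), the charge of starting material barely shows in the rate. Oak, at 0.376 mM, reaches 0.0193 M d⁻¹: the rate grows by a factor 1.24 for a factor 1.50 in catalyst.

the same everywhere: gas 3.4 mM (held)

| charge | starting material | free catalyst | remark | time |
|---|---|---|---|---|
| alder | 0.066 M | 0.38 mol% | run made earlier |  |
| oak | 0.066 M | 0.57 mol% | run made earlier |  |
| ash | 0.033 M | 0.76 mol% | run made earlier |  |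
| flask | 0.066 M | 0.76 mol% |  | 2.5 d |

- alder (time / d: target / %, starting material / %): 0.417: 8, 90; 0.833: 19, 78; 1.25: 28, 71; 1.67: 37, 63; 2.00: 45, 52; 2.50: 59, 42; 3.00: 71, 32
- oak (time / d: target / %, starting material / %): 0.167: 2, 94; 0.500: 14, 90; 0.833: 24, 74; 1.25: 36, 62; 1.67: 47, 53; 2.50: 73, 27; 3.00: 89, 13
- ash (time / d: target / %, starting material / %): 0.625: 26, 72; 1.25: 54, 44; 1.67: 76, 24; 2.50: 99, 0; 3.00: 97, 0

(each reading ± 1.5 percentage points)

- at the start none of the gas is in solution
- reagent is what gas becomes in solution

* the target standing at 2.5 d, as a percentage of the starting material charged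
* concentration of reagent in solution at 2.5 d, in percent of saturation

So a supply is taken to stand in series with the catalyst: the reciprocal rate is a constant plus a term inverse in c(free catalyst). Alder and oak then give 0.0367 M d⁻¹, a reading with their scatter, for the transfer ceiling (mass-transfer limit), the rate at which gas enters a solution holding no reagent. Entry is taken to fall in proportion as reagent nears saturation, so in this reckoning, where entry equals use, c(reagent) stands at one minus rate over ceiling, in parts of saturation.

For the flask, at 0.502 mM, this reckoning gives 0.0219 M d⁻¹, hence 82.8% target and 40.4% of saturation. The forecast, from “gas transfer and catalytic consumption acting in series”, says 83% (78% to 88%) and 45% (34% to 56%); this reckoning's reagent lies lower.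

The flask gives 83.3% target and 38.2% of saturation.

    starting material + free catalyst → catalyst intermediate A (k = 1.40 L mol⁻¹ s⁻¹)
    reagent + catalyst intermediate A ⇌ catalyst intermediate B (K = 290 L mol⁻¹, k = 0.640 L mol⁻¹ s⁻¹)
    catalyst intermediate B ⇌ catalyst intermediate C (K = 51.0, k = 0.0110 s⁻¹)
    catalyst intermediate C → by-product + catalyst intermediate D (k = 0.0380 s⁻¹)
    catalyst intermediate D → free catalyst + target (k = 0.00380 s⁻¹)
    gas ⇌ reagent, rate k6*(csat - [reagent]) (kL = 1.20 × 10⁻⁴ s⁻¹)
    free catalyst + by-product ⇌ idle complex (K = 31.0 L mol⁻¹, k = 0.0120 L mol⁻¹ s⁻¹)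

The flask's c(reagent) already stands at 36.0% of saturation at 0.250 d. The flask's mean rate, 0.0220 M d⁻¹, held against the ceiling gives 40.1%. A neighbour flask with 0.19 mol% of free catalyst reaches 34.7% target, a mean rate of 0.00916 M d⁻¹, for which the ceiling gives c(reagent) = 2.55 mM; that neighbour holds 2.50 mM of reagent at 2.50 d.

The runs are calculated for substances that don't exist, and the scatter is random.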